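## Retrosynthetic overview

1. Dienone ring numbering: C1' (bonded to C3 of the isoindolinone), C2' (C–OH), C3' (CH), C4' (C–CH3), C5' (gem-diprenyl), C6' (C=O). The enabling feature is the array C2'(O)–C1'–C6'(O)–C5'(quaternary): these four atoms are the ring atoms of a 3-alkoxycyclobut-2-enone, and the quaternary C5' forbids aromatisation after ring expansion.
2. Key disconnection at C2'–C3' and C4'–C5': cyclobutenone 16, which holds a temporary strained C2'–C5' bond, plus propyne. Zerovalent nickel inserts the alkyne into that bond (four- to six-membered ring expansion); enol ether hydrolysis then gives the target.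
3. 16 comes from a ketene/ynol ether [2+2] of bis(prenyl)ketene with ynol ether 9. 9 comes from addition of ethoxyethynylmagnesium chloride to the (S)-N-tert-butanesulfinyl imine of methyl 2-formyl-3-methoxybenzoate with lactam closure, which sets C3.
4. Ring order: benzene ring bought; lactam ring (step 4); temporary four-membered ring (step 7); six-membered dienone ring (step 9).

Key step: step 9

Remark: the target is treated as the drawn enol tautomer of the cyclic 1,3-dione. The C3 descriptor is R in the alkynyl compounds 8 and 9 and S from 15 onward only because the CIP priorities change; the spatial arrangement is that of the target throughout.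

## Route

Step 1
Reactants: 1 methyl 3-methoxy-2-methylbenzoate
Product: 2 methyl 2-(bromomethyl)-3-methoxybenzoate
Conditions: NBS (1.05 equiv), AIBN (5 mol%), PhCF3, 80 °C
Reagents that add atoms: N-bromosuccinimide O=C1CCC(=O)N1Br
Why: Wohl–Ziegler radical bromination should take the only benzylic C–H position, and limiting the NBS should hold it at the monobromide.

Step 2
Reactants: 2 methyl 2-(bromomethyl)-3-methoxybenzoate
Product: 3 methyl 2-formyl-3-methoxybenzoate
Conditions: NMO (3 equiv), 4 Å MS, MeCN, rt
Reagents that add atoms: N-methylmorpholine N-oxide C[N+]1([O-])CCOCC1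
Why: Kornblum-type oxidation (O-alkylation of the N-oxide by the benzylic bromide, then elimination) should give the aldehyde without over-oxidation and leave the ester alone.

Step 3
Reactants: 3 methyl 2-formyl-3-methoxybenzoate; 4 (S)-2-methylpropane-2-sulfinamide
Product: 5 methyl 2-[(E)-{[(S)-tert-butylsulfinyl]imino}methyl]-3-methoxybenzoate
Conditions: KHSO4, toluene, 45 °C
Reagents that add atoms: none
Why: acid-promoted condensation of an aldehyde with tert-butanesulfinamide should give the (E)-N-sulfinyl aldimine without transesterification; the sulfur stereocentre comes unchanged from 4.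

Step 4
Reactants: 5 methyl 2-[(E)-{[(S)-tert-butylsulfinyl]imino}methyl]-3-methoxybenzoate; 6 ethoxyethyne
Product: 9 (R)-2-[(S)-tert-butylsulfinyl]-3-(ethoxyethynyl)-4-methoxyisoindolin-1-one, via ethoxyethynylmagnesium chloride 7 (not isolated), via open-chain magnesium sulfinamide 8 (not isolated)
Conditions: 6, i-PrMgCl, THF, 0 °C; then 5, CH2Cl2, −78 °C → rt
Reagents that add atoms: none
Why: addition of an alkynylmagnesium halide to an N-tert-butanesulfinyl aldimine in a weakly coordinating medium should pass through the six-membered magnesium-chelated chair transition state (tert-butyl equatorial), which for the (S)-sulfinyl imine delivers the alkynyl group to the Re face and sets C3 as R, after which the N-magnesio sulfinamide should close onto the ortho methyl ester (5-exo-trig acyl substitution) on warming; a minor diastereomer can be removed on silica.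

Step 5
Reactants: 10 5-methylhex-4-enoic acid; 11 1-bromo-3-methylbut-2-ene (prenyl bromide)
Product: 12 5-methyl-2-(3-methylbut-2-en-1-yl)hex-4-enoic acid
Conditions: LiN(i-Pr)2 (2.2 equiv), THF, −78 → 0 °C; then 11, −78 °C → rt; aq. HCl work-up
Reagents that add atoms: none
Why: alkylation of the carboxylic acid dianion (enediolate) by SN2 at the primary allylic bromide should give the α,α-diprenyl acid, whose α-carbon carries two identical prenyl groups and is no stereocentre.

Step 6
Reactants: 12 5-methyl-2-(3-methylbut-2-en-1-yl)hex-4-enoic acid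
Product: 13 5-methyl-2-(3-methylbut-2-en-1-yl)hex-4-enoyl chloride
Conditions: (COCl)2, DMF (cat.), CH2Cl2, 0 °C → rt
Reagents that add atoms: oxalyl chloride O=C(Cl)C(=O)Cl
Why: acid chloride formation through the Vilsmeier-type chloroiminium intermediate should proceed under conditions mild enough to spare the trisubstituted alkenes.

Step 7
Reactants: 9 (R)-2-[(S)-tert-butylsulfinyl]-3-(ethoxyethynyl)-4-methoxyisoindolin-1-one; 13 5-methyl-2-(3-methylbut-2-en-1-yl)hex-4-enoyl chloride
Product: 15 (S)-2-[(S)-tert-butylsulfinyl]-3-[2-ethoxy-3,3-bis(3-methylbut-2-en-1-yl)-4-oxocyclobut-1-en-1-yl]-4-methoxyisoindolin-1-one, via bis(prenyl)ketene 14 (not isolated)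
Conditions: Et3N (3 equiv), 13 added slowly, toluene, 60 °C
Reagents that add atoms: none
Why: dehydrochlorination should give the dialkylketene, which should undergo the regioselective thermal [2+2] cycloaddition of ketenes with ynol ethers (nucleophilic alkyne carbon to the ketene carbonyl carbon, closure at the oxygen-bearing carbon) to the 3-ethoxycyclobutenone; the N-sulfinyl lactam has no N–H to acylate, C3 is not touched, and any base-induced epimerisation would show as a separable sulfinyl diastereomer.

Step 8
Reactants: 15 (S)-2-[(S)-tert-butylsulfinyl]-3-[2-ethoxy-3,3-bis(3-methylbut-2-en-1-yl)-4-oxocyclobut-1-en-1-yl]-4-methoxyisoindolin-1-one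
Product: 16 (S)-3-[2-ethoxy-3,3-bis(3-methylbut-2-en-1-yl)-4-oxocyclobut-1-en-1-yl]-4-methoxyisoindolin-1-one
Conditions: HCl (1.25 M in EtOH, 0.5 equiv), CH2Cl2, 0 °C
Reagents that add atoms: none
Why: acid-catalysed ethanolysis of the S–N bond (the usual removal of the tert-butanesulfinyl auxiliary, faster still on an N-acyl sulfinamide) should free the lactam N–H, while ethanol makes any exchange at the ethyl enol ether degenerate and the short cold exposure spares the prenyl groups and the four-membered ring.

Step 9
Reactants: 16 (S)-3-[2-ethoxy-3,3-bis(3-methylbut-2-en-1-yl)-4-oxocyclobut-1-en-1-yl]-4-methoxyisoindolin-1-one; 17 propyne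
Product: 18 (S)-3-[2-ethoxy-4-methyl-3,3-bis(3-methylbut-2-en-1-yl)-6-oxocyclohexa-1,4-dien-1-yl]-4-methoxyisoindolin-1-one
Conditions: Ni(cod)2 (10 mol%), PPh3 (20 mol%), 17 (1 M in THF, 4 equiv, slow addition), toluene, 0 °C → rt
Reagents that add atoms: none
Why: Proposed new method: zerovalent nickel should insert into the strained bond between the carbonyl carbon and the gem-diprenyl carbon of the cyclobutenone to give a nickel-bound vinylketene (nickelacyclopentenone), propyne should couple through its unsubstituted carbon with the acyl carbon, and C–C reductive elimination between the methyl-bearing alkenyl carbon and the gem-diprenyl carbon should release the cyclohexa-2,5-dienone and the catalyst. The closest known reaction type is the Ni(cod)2-catalysed [4+2] benzannulation of cyclobutenones with alkynes to phenols, which inserts the alkyne between the same two ring atoms; it has not been shown for 4,4-dialkyl-3-alkoxycyclobutenones, where the quaternary carbon makes the dienone the end point, nor reliably for a terminal alkyne. The six-membered ring is closed by reductive elimination from a seven-membered alkenyl/oxa-allyl nickelacycle, a formal [4+2] ring expansion in which the temporary four-membered ring is consumed. No new stereocentre arises, since the quaternary carbon carries two identical prenyl groups, and the C3 centre is remote from the metal and is not deprotonated under these neutral conditions. The step needs regioselectivity (CH to the carbonyl carbon, C–CH3 to the quaternary carbon) and chemoselectivity over alkyne oligomerisation, prenyl alkene insertion and β-hydride loss: the first should follow from the H versus CH3 size difference at the first C–C bond formation at the exposed acyl terminus (the fully substituted terminus cannot insert first), the others from slow addition of propyne, the low insertion aptitude of trisubstituted alkenes and the π-bound vinylketene character of the hindered terminus.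

Step 10
Reactants: 18 (S)-3-[2-ethoxy-4-methyl-3,3-bis(3-methylbut-2-en-1-yl)-6-oxocyclohexa-1,4-dien-1-yl]-4-methoxyisoindolin-1-one
Product: 19 (S)-3-[2-hydroxy-4-methyl-5,5-bis(3-methylbut-2-en-1-yl)-6-oxocyclohexa-1,3-dien-1-yl]-4-methoxyisoindolin-1-one (CNP0508988.1)
Conditions: 1 M aq. HCl, THF, 0 °C → rt
Reagents that add atoms: water O
Why: acid hydrolysis of the vinylogous ethyl ester (protonation, water addition at the ethoxy-bearing carbon, loss of ethanol) should give the cyclic 1,3-dione, which settles as the linearly conjugated enol of the target, and dilute acid at low temperature should leave the prenyl groups and the C3 centre untouched.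

## Compound list

1 | methyl 3-methoxy-2-methylbenzoate | COC(=O)c1cccc(OC)c1C | starting material
2 | methyl 2-(bromomethyl)-3-methoxybenzoate | COC(=O)c1cccc(OC)c1CBr | intermediate
3 | methyl 2-formyl-3-methoxybenzoate | COC(=O)c1cccc(OC)c1C=O | intermediate
4 | (S)-2-methylpropane-2-sulfinamide | CC(C)(C)[S@](=O)N | starting material
5 | methyl 2-[(E)-{[(S)-tert-butylsulfinyl]imino}methyl]-3-methoxybenzoate | COC(=O)c1cccc(OC)c1/C=N/[S@@](=O)C(C)(C)C | intermediate
6 | ethoxyethyne (ethoxyacetylene) | CCOC#C | starting material
7 | ethoxyethynylmagnesium chloride | CCOC#C[Mg]Cl | intermediate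
8 | methyl 2-[(1R)-1-{[(S)-tert-butylsulfinyl]amino}-3-ethoxyprop-2-yn-1-yl]-3-methoxybenzoate (present as its N-chloromagnesium salt) | COC(=O)c1cccc(OC)c1[C@@H](C#COCC)N[S@@](=O)C(C)(C)C | intermediate
9 | (R)-2-[(S)-tert-butylsulfinyl]-3-(ethoxyethynyl)-4-methoxyisoindolin-1-one | COc1cccc2c1[C@@H](C#COCC)N([S@@](=O)C(C)(C)C)C2=O | intermediate
10 | 5-methylhex-4-enoic acid | CC(C)=CCCC(=O)O | starting material
11 | 1-bromo-3-methylbut-2-ene (prenyl bromide) | CC(C)=CCBr | starting material
12 | 5-methyl-2-(3-methylbut-2-en-1-yl)hex-4-enoic acid | CC(C)=CCC(CC=C(C)C)C(=O)O | intermediate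
13 | 5-methyl-2-(3-methylbut-2-en-1-yl)hex-4-enoyl chloride | CC(C)=CCC(CC=C(C)C)C(=O)Cl | intermediate
14 | 2,2-bis(3-methylbut-2-en-1-yl)ethen-1-one (bis(prenyl)ketene) | O=C=C(CC=C(C)C)CC=C(C)C | intermediate
15 | (S)-2-[(S)-tert-butylsulfinyl]-3-[2-ethoxy-3,3-bis(3-methylbut-2-en-1-yl)-4-oxocyclobut-1-en-1-yl]-4-methoxyisoindolin-1-one | COc1cccc2c1[C@@H](C1=C(OCC)C(CC=C(C)C)(CC=C(C)C)C1=O)N([S@@](=O)C(C)(C)C)C2=O | intermediate
16 | (S)-3-[2-ethoxy-3,3-bis(3-methylbut-2-en-1-yl)-4-oxocyclobut-1-en-1-yl]-4-methoxyisoindolin-1-one | COc1cccc2c1[C@@H](C1=C(OCC)C(CC=C(C)C)(CC=C(C)C)C1=O)NC2=O | intermediate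
17 | propyne | CC#C | starting material
18 | (S)-3-[2-ethoxy-4-methyl-3,3-bis(3-methylbut-2-en-1-yl)-6-oxocyclohexa-1,4-dien-1-yl]-4-methoxyisoindolin-1-one | COc1cccc2c1[C@@H](C1=C(OCC)C(CC=C(C)C)(CC=C(C)C)C(C)=CC1=O)NC2=O | intermediate
19 | (S)-3-[2-hydroxy-4-methyl-5,5-bis(3-methylbut-2-en-1-yl)-6-oxocyclohexa-1,3-dien-1-yl]-4-methoxyisoindolin-1-one | COc1cccc2c1[C@@H](C1=C(O)C=C(C)C(CC=C(C)C)(CC=C(C)C)C1=O)NC2=O | target

## Step count and risks

Total step count: 10. Longest linear sequence: 8 steps (1, 2, 3, 4, 7, 8, 9, 10); steps 5 and 6 form the side branch that joins at step 7.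

**Risk 1, step 9.** The zerovalent nickel may fail to open the hindered, electron-rich four-membered ring, propyne may oligomerise faster than it is captured, or the alkyne may insert with the reverse orientation (methyl next to the carbonyl). The fallback uses known chemistry, sets out from 16 and comes back at 18. 16 is treated with (E)-prop-1-en-1-yllithium (2.2 equiv, THF, −78 °C; the first equivalent is consumed by the lactam N–H), and 1,2-addition to the cyclobutenone carbonyl should give the 1-propenylcyclobutenol adduct F1 as its alkoxide. On warming, the alkoxide should undergo the known oxyanion-accelerated 4π electrocyclic ring opening and 6π electrocyclic closure of 1-alkenylcyclobut-2-en-1-olates. In the closure, the methyl-bearing propenyl carbon bonds to the gem-diprenyl carbon, so the regiochemistry is fixed by connectivity. Protonation should give the 5,6-dihydro ketone F2 as a mixture of epimers at the methyl-bearing carbon, which does not matter. Enolisation with LiN(SiMe3)2 (2.2 equiv) and treatment with N-tert-butylbenzenesulfinimidoyl chloride at −78 °C should dehydrogenate F2 to 18.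

**Risk 2, step 7.** The internal ynol ether is hindered and inductively deactivated, so the cycloaddition may be slow enough for ketene dimerisation or acyl transfer to take over, or the base may epimerise C3. The fallback sets out from 13 (with 6 and 3) and comes back at 16. Ketene 14, generated as in step 7, is combined with the unhindered parent ynol ether 6 to give 3-ethoxy-4,4-bis(3-methylbut-2-en-1-yl)cyclobut-2-en-1-one F3. Aqueous HCl should hydrolyse it to the strongly acidic enol 3-hydroxy-4,4-bis(3-methylbut-2-en-1-yl)cyclobut-2-en-1-one F4. In parallel, 3 and ammonia in methanol should give 3-hydroxy-4-methoxyisoindolin-1-one F5. A chiral BINOL-derived phosphoric acid should promote loss of water from F5 and enantioselective Mannich-type amidoalkylation by F4 to give the hydroxycyclobutenone lactam F6. O-Ethylation with Et3OBF4 and i-Pr2NEt should then give 16; the two enol oxygens are equivalent through the local symmetry of the 1,3-dione, and the lactam N–H is far less acidic.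

**Risk 3, step 4.** Facial selectivity may be poor or reversed because the ortho ester and ortho methoxy groups compete with the sulfinyl oxygen for magnesium; the lactam may close incompletely; or the Grignard reagent may attack the ester. The fallback replaces auxiliary control by catalyst control, sets out from 3 (with 6) and comes back at 16. 3 is condensed with 4-methoxyaniline to the N-aryl aldimine F7. CuOTf with a chiral pybox ligand (the enantiomer that delivers the R amine) should add 6 enantioselectively to give the propargylic amine F8. F8 should close onto the ester to give the N-aryl lactam F9; this is the known alkynylation/lactamisation cascade of 2-formylbenzoates. [2+2] cycloaddition with ketene 14 as in step 7 should give the N-aryl cyclobutenone F10. Oxidative removal of the 4-methoxyphenyl group with (NH4)2Ce(NO3)6 in aqueous MeCN at 0 °C should give 16.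

Further compounds
F1 | step 9 | (3S)-3-[2-ethoxy-4-hydroxy-3,3-bis(3-methylbut-2-en-1-yl)-4-[(E)-prop-1-en-1-yl]cyclobut-1-en-1-yl]-4-methoxyisoindolin-1-one (carbinol epimers) | COc1cccc2c1[C@@H](C1=C(OCC)C(CC=C(C)C)(CC=C(C)C)C1(O)/C=C/C)NC2=O
F2 | step 9 | (3S)-3-[2-ethoxy-4-methyl-3,3-bis(3-methylbut-2-en-1-yl)-6-oxocyclohex-1-en-1-yl]-4-methoxyisoindolin-1-one (epimers at the methyl-bearing carbon) | COc1cccc2c1[C@@H](C1=C(OCC)C(CC=C(C)C)(CC=C(C)C)C(C)CC1=O)NC2=O
F3 | step 7 | 3-ethoxy-4,4-bis(3-methylbut-2-en-1-yl)cyclobut-2-en-1-one | CCOC1=CC(=O)C1(CC=C(C)C)CC=C(C)C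
F4 | step 7 | 3-hydroxy-4,4-bis(3-methylbut-2-en-1-yl)cyclobut-2-en-1-one | OC1=CC(=O)C1(CC=C(C)C)CC=C(C)C
F5 | step 7 | 3-hydroxy-4-methoxyisoindolin-1-one (racemic) | COc1cccc2c1C(O)NC2=O
F6 | step 7 | (S)-3-[2-hydroxy-3,3-bis(3-methylbut-2-en-1-yl)-4-oxocyclobut-1-en-1-yl]-4-methoxyisoindolin-1-one | COc1cccc2c1[C@@H](C1=C(O)C(CC=C(C)C)(CC=C(C)C)C1=O)NC2=O
F7 | step 4 | methyl 3-methoxy-2-[(E)-{(4-methoxyphenyl)imino}methyl]benzoate | COC(=O)c1cccc(OC)c1/C=N/c1ccc(OC)cc1
F8 | step 4 | methyl 2-[(1R)-3-ethoxy-1-[(4-methoxyphenyl)amino]prop-2-yn-1-yl]-3-methoxybenzoate | COC(=O)c1cccc(OC)c1[C@@H](C#COCC)Nc1ccc(OC)cc1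
F9 | step 4 | (R)-3-(ethoxyethynyl)-4-methoxy-2-(4-methoxyphenyl)isoindolin-1-one | COc1cccc2c1[C@@H](C#COCC)N(c1ccc(OC)cc1)C2=O
F10 | step 4 | (S)-3-[2-ethoxy-3,3-bis(3-methylbut-2-en-1-yl)-4-oxocyclobut-1-en-1-yl]-4-methoxy-2-(4-methoxyphenyl)isoindolin-1-one | COc1cccc2c1[C@@H](C1=C(OCC)C(CC=C(C)C)(CC=C(C)C)C1=O)N(c1ccc(OC)cc1)C2=O
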